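**Retrosynthetic overview**

1. Atom labels follow the open C20 chain: C1=C2 vinyl, C3 carbinol, ring C6–C7–C8–C9–C10–C11, C12–C15 the hydroxypentenyl arm. C3–OH and vinyl ⇒ methyl ketone: the C3–O bond comes from catalyst-controlled epoxide formation, the vinyl group from ylide opening of that epoxide.
2. (E)-C13=C14 and C15–OH ⇒ allyl group on C11 plus 2-methylbut-3-en-2-ol (cross-metathesis).
3. Cyclohexane ring (the only ring; C6–C11 bond), C10–Br and C7–O ⇒ acyclic (10R,11R)-epoxy enone. The epoxide is turned into the C10/C11 bromonium ion, the C6=C7 alkene closes the ring and the ketone oxygen caps C7 (new step).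
4. Key disconnection: the two epoxide C–O bonds ⇒ hydroxyl-directed Ti/tartrate epoxidation of a C12 allylic alcohol. This picks C10=C11 out of two trisubstituted alkenes and fixes the absolute configuration later relayed to C10, C11, C6 and C7.
5. Allylic alcohol ⇒ (E)-geranylacetone by SeO2 oxidation of the terminal (E)-methyl; the vinyl unit on C12 comes from cuprate displacement of the epoxy triflate. Ring order: the carbocycle is formed once, in step 4, together with a transient dihydropyran that is opened on work-up.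

Assumption: (E)-geranylacetone of at least 97% E purity is used (the commercial E/Z mixture would need prior separation).

**Route**

Step 1
Reactants: 1 (5E)-6,10-dimethylundeca-5,9-dien-2-one ((E)-geranylacetone)
Product: 2 (5E,9E)-11-hydroxy-6,10-dimethylundeca-5,9-dien-2-one
Conditions: SeO2 (0.1 equiv), t-BuOOH (2.5 equiv), salicylic acid (0.1 equiv), CH2Cl2, 0 °C to rt, stopped at about 60% conversion
Reagents that add atoms: tert-butyl hydroperoxide, CC(C)(C)OO
Why: Selenium dioxide allylic oxidation (ene reaction followed by [2,3]-sigmatropic shift, reoxidised by t-BuOOH) hydroxylates the (E)-methyl group (C12) of the terminal, least hindered trisubstituted alkene and leaves the ketone alone at room temperature; no stereocentre is formed and the run is stopped early so that the C12 aldehyde and C8 oxidation stay minor.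

Step 2
Reactants: 2 (5E,9E)-11-hydroxy-6,10-dimethylundeca-5,9-dien-2-one
Product: 3 (5E)-8-[(2R,3R)-3-(hydroxymethyl)-3-methyloxiran-2-yl]-6-methyloct-5-en-2-one
Conditions: Ti(OiPr)4 (0.1 equiv), D-(−)-diethyl tartrate (0.12 equiv), t-BuOOH (2 equiv, in decane), 4 Å molecular sieves, CH2Cl2, −20 °C
Reagents that add atoms: tert-butyl hydroperoxide, CC(C)(C)OO
Why: Sharpless asymmetric epoxidation: titanium binds the allylic hydroxyl so that only the C10=C11 alkene is epoxidised, and D-(−)-diethyl tartrate directs oxygen to the face that gives the (2R,3R)-epoxy alcohol (the mirror image of the (2S,3S) product that L-(+)-tartrate gives with (E)-2-methylalk-2-en-1-ols), which sets C10 and C11 with above 90% ee.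

Step 3
Reactants: 3 (5E)-8-[(2R,3R)-3-(hydroxymethyl)-3-methyloxiran-2-yl]-6-methyloct-5-en-2-one
Product: 5 (5E)-6-methyl-8-[(2R,3R)-3-methyl-3-(prop-2-en-1-yl)oxiran-2-yl]oct-5-en-2-one, via epoxy triflate 4 (not isolated)
Conditions: (CF3SO2)2O (1.1 equiv), 2,6-lutidine (1.3 equiv), CH2Cl2, −78 °C; then (CH2=CH)2CuMgBr [from CH2=CHMgBr (3 equiv) and CuBr·SMe2 (1.5 equiv)], THF, −78 to −40 °C
Reagents that add atoms: vinylmagnesium bromide, C=C[Mg]Br
Why: Sulfonate formation then SN2 substitution by an organocuprate: the primary triflate, activated by the adjacent strained ring, is displaced by the soft divinylcuprate at −78 °C much faster than the cuprate adds to the ketone or opens the trisubstituted epoxide, so the epoxide stereocentres are untouched.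

Step 4
Reactants: 5 (5E)-6-methyl-8-[(2R,3R)-3-methyl-3-(prop-2-en-1-yl)oxiran-2-yl]oct-5-en-2-one
Product: 7 4-[(1S,2S,3S,6S)-3-bromo-6-hydroxy-2,6-dimethyl-2-(prop-2-en-1-yl)cyclohexyl]butan-2-one, via bromo enol ether 6 (not isolated)
Conditions: [Ph3PBr]+ CF3SO3− (1.2 equiv, made from Ph3PBr2 and AgOSO2CF3 in CH2Cl2, AgBr filtered off), 2,6-di-tert-butyl-4-methylpyridine (2 equiv), CH2Cl2/CH3NO2, 0.01 M, −78 to −20 °C; then 1 M HCl, THF, 0 °C
Reagents that add atoms: dibromotriphenylphosphorane, BrP(Br)(c1ccccc1)(c1ccccc1)c1ccccc1; water, O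
Why: Proposed new method: deoxygenative bromonium-ion generation from an epoxide coupled to a cation–olefin cyclisation; the oxophilic phosphonium binds the epoxide oxygen and releases its single bromide, which opens the ring with inversion (first stage of the known Ph3PBr2 epoxide-to-dibromide reaction); because the only counter-ion left is triflate, loss of Ph3P=O is assisted by the neighbouring bromine and gives one enantiomer of the C10/C11 bromonium ion on the face opposite to the former oxygen; C6 of the (E)-C6=C7 alkene attacks C11 through a chair transition state while the ketone oxygen adds to C7 in an anti sense, so C10 (inversion), C11 (net retention), C6 and C7 (equatorial side chain and oxygen) are set together, and aqueous acid hydrolyses the enol ether 6 to the hydroxy ketone; the closest known reactions are enantiospecific bromonium polyene cyclisations started from enantioenriched bromohydrin esters or vicinal bromochlorides and carbonyl-oxygen-terminated bromonium cyclisations of geranylacetone-type dienones.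

Step 5
Reactants: 7 4-[(1S,2S,3S,6S)-3-bromo-6-hydroxy-2,6-dimethyl-2-(prop-2-en-1-yl)cyclohexyl]butan-2-one; 8 2-methylbut-3-en-2-ol
Product: 9 4-[(1S,2S,3S,6S)-3-bromo-6-hydroxy-2-[(2E)-4-hydroxy-4-methylpent-2-en-1-yl]-2,6-dimethylcyclohexyl]butan-2-one
Conditions: 8 (8 equiv), second-generation Grubbs catalyst (5 mol %), CH2Cl2, 40 °C
Reagents that add atoms: none
Why: Olefin cross-metathesis: the unhindered allyl group couples with the excess tertiary allylic alcohol, which homodimerises only slowly, and the reversible reaction settles on the (E)-alkene; ethene is lost and no stereocentre is touched.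

Step 6
Reactants: 9 4-[(1S,2S,3S,6S)-3-bromo-6-hydroxy-2-[(2E)-4-hydroxy-4-methylpent-2-en-1-yl]-2,6-dimethylcyclohexyl]butan-2-one
Product: 10 (1S,2S,3S,4S)-4-bromo-3-[(2E)-4-hydroxy-4-methylpent-2-en-1-yl]-1,3-dimethyl-2-[2-[(2S)-2-methyloxiran-2-yl]ethyl]cyclohexan-1-ol
Conditions: LaLi3[(S)-1,1'-binaphthalene-2,2'-diolate]3 (5 mol %), [2,4,6-(MeO)3C6H2]3P=O (5 mol %), CH2=S(O)(CH3)2 [1.3 equiv, from (CH3)3S(O)I and NaH], 5 Å molecular sieves, THF, rt
Reagents that add atoms: trimethylsulfoxonium iodide, C[S+](C)(C)=O.[I-]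
Why: Catalytic asymmetric Corey–Chaykovsky epoxidation: the lanthanum–lithium binaphthoxide holds the methyl ketone and the sulfoxonium ylide together and transfers CH2 to the Re face (methyl versus primary alkyl discrimination), which forms the C3–O bond as the (S)-epoxide under catalyst control independent of the distant ring; the weakly basic ylide leaves the hydroxyls and the bromide alone.

Step 7
Reactants: 10 (1S,2S,3S,4S)-4-bromo-3-[(2E)-4-hydroxy-4-methylpent-2-en-1-yl]-1,3-dimethyl-2-[2-[(2S)-2-methyloxiran-2-yl]ethyl]cyclohexan-1-ol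
Product: 11 (1S,2S,3S,4S)-4-bromo-2-[(3S)-3-hydroxy-3-methylpent-4-en-1-yl]-3-[(2E)-4-hydroxy-4-methylpent-2-en-1-yl]-1,3-dimethylcyclohexan-1-ol
Conditions: (CH3)3SI (6 equiv), n-BuLi (5.8 equiv), THF, −10 °C to rt; aq NH4Cl
Reagents that add atoms: trimethylsulfonium iodide, C[S+](C)C.[I-]
Why: Sulfonium ylide opening of a terminal epoxide to the one-carbon-longer allylic alcohol: the ylide attacks the epoxide CH2, and the betaine loses Me2S by ylide formation and syn-elimination to give the vinyl group, while the C3–O bond and its (S) configuration are not touched; the equatorial bromide next to a quaternary carbon has no antiperiplanar hydrogen and resists substitution.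

**Compound list**

1 | (5E)-6,10-dimethylundeca-5,9-dien-2-one ((E)-geranylacetone) | CC(=O)CC/C=C(\C)CCC=C(C)C | starting material
2 | (5E,9E)-11-hydroxy-6,10-dimethylundeca-5,9-dien-2-one | CC(=O)CC/C=C(\C)CC/C=C(\C)CO | intermediate
3 | (5E)-8-[(2R,3R)-3-(hydroxymethyl)-3-methyloxiran-2-yl]-6-methyloct-5-en-2-one | CC(=O)CC/C=C(\C)CC[C@H]1O[C@]1(C)CO | intermediate
4 | [(2R,3R)-2-methyl-3-[(3E)-3-methyl-7-oxooct-3-en-1-yl]oxiran-2-yl]methyl trifluoromethanesulfonate | CC(=O)CC/C=C(\C)CC[C@H]1O[C@]1(C)COS(=O)(=O)C(F)(F)F | intermediate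
5 | (5E)-6-methyl-8-[(2R,3R)-3-methyl-3-(prop-2-en-1-yl)oxiran-2-yl]oct-5-en-2-one | CC(=O)CC/C=C(\C)CC[C@H]1O[C@]1(C)CC=C | intermediate
6 | (4aS,5S,6S,8aS)-6-bromo-2,5,8a-trimethyl-5-(prop-2-en-1-yl)-4a,5,6,7,8,8a-hexahydro-4H-chromene | CC1=CC[C@H]2[C@](C)(CC=C)[C@@H](Br)CC[C@]2(C)O1 | intermediate
7 | 4-[(1S,2S,3S,6S)-3-bromo-6-hydroxy-2,6-dimethyl-2-(prop-2-en-1-yl)cyclohexyl]butan-2-one | CC(=O)CC[C@H]1[C@](C)(CC=C)[C@@H](Br)CC[C@]1(C)O | intermediate
8 | 2-methylbut-3-en-2-ol | CC(C)(O)C=C | starting material
9 | 4-[(1S,2S,3S,6S)-3-bromo-6-hydroxy-2-[(2E)-4-hydroxy-4-methylpent-2-en-1-yl]-2,6-dimethylcyclohexyl]butan-2-one | CC(=O)CC[C@H]1[C@](C)(C/C=C/C(C)(C)O)[C@@H](Br)CC[C@]1(C)O | intermediate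
10 | (1S,2S,3S,4S)-4-bromo-3-[(2E)-4-hydroxy-4-methylpent-2-en-1-yl]-1,3-dimethyl-2-[2-[(2S)-2-methyloxiran-2-yl]ethyl]cyclohexan-1-ol | C[C@@]1(CO1)CC[C@H]2[C@](C)(C/C=C/C(C)(C)O)[C@@H](Br)CC[C@]2(C)O | intermediate
11 | (1S,2S,3S,4S)-4-bromo-2-[(3S)-3-hydroxy-3-methylpent-4-en-1-yl]-3-[(2E)-4-hydroxy-4-methylpent-2-en-1-yl]-1,3-dimethylcyclohexan-1-ol | C=C[C@@](C)(O)CC[C@H]1[C@](C)(C/C=C/C(C)(C)O)[C@@H](Br)CC[C@]1(C)O | target

**Step count and risks**

Total step count: 7. Longest linear sequence: 7 steps (1 to 11); 8 joins at step 5.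

Steps most likely to fail:

Step 4 (the new step). The activated epoxide may be attacked by the C6=C7 alkene before bromide is delivered, or the bromonium ion may lose a proton from C12 instead of cyclising. The fallback uses known reactions, sets out from 5 and comes back to the route at 7. The epoxide is opened at its less substituted carbon with Li2NiBr4 (THF, 0 °C) to the bromohydrin (5E,9S,10R)-9-bromo-10-hydroxy-6,10-dimethyltrideca-5,12-dien-2-one F1. The tertiary hydroxyl is exchanged for chloride with retention through bromine participation (SOCl2, 2,6-lutidine, CH2Cl2, −20 °C) to give (5E,9S,10R)-9-bromo-10-chloro-6,10-dimethyltrideca-5,12-dien-2-one F2. The tertiary chloride is then solvolysed in (CF3)2CHOH over K2CO3, the established way to release an enantioenriched bromonium ion from a vicinal bromochloride for a polyene cyclisation, and the enol ether 6 is hydrolysed as before to reach 7.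

Step 3. The triflate sits on a carbon next to a fully substituted epoxide carbon, and the cuprate may touch the ketone. The fallback reverses the order of C–C and C–O bond formation, sets out from 2 and comes back at 5. Compound 2 is converted into the chloride (5E,9E)-11-chloro-6,10-dimethylundeca-5,9-dien-2-one F3 (CH3SO2Cl, LiCl, 2,4,6-collidine, DMF, 0 °C). F3 is coupled with tributyl(vinyl)stannane (Pd2(dba)3, tri(2-furyl)phosphine, THF, 50 °C) to the triene (5E,9E)-6,10-dimethyltrideca-5,9,12-trien-2-one F4. F4 is epoxidised with the D-fructose-derived Shi ketone and KHSO5 (pH 10.5, 0 °C, about half conversion), which gives (R,R)-epoxides from (E)-trisubstituted alkenes. Because the hydroxyl direction is lost, 5 forms together with its regioisomer 4-[(2R,3R)-3-methyl-3-[(3E)-4-methylhepta-3,6-dien-1-yl]oxiran-2-yl]butan-2-one F5 and is separated from it by chromatography.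

Step 6. The two free tertiary hydroxyls may disturb the lanthanum–lithium catalyst and lower the selectivity at C3. The fallback gives up catalyst control for separation, sets out from 9 and comes back at 11, bypassing 10. CH2=CHMgBr (4 equiv) with CeCl3 in THF at −78 °C adds to the ketone and gives 11 together with its C3 epimer (1S,2S,3S,4S)-4-bromo-2-[(3R)-3-hydroxy-3-methylpent-4-en-1-yl]-3-[(2E)-4-hydroxy-4-methylpent-2-en-1-yl]-1,3-dimethylcyclohexan-1-ol F6, which is removed by preparative HPLC.

Further compounds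
F1 | step 4 | (5E,9S,10R)-9-bromo-10-hydroxy-6,10-dimethyltrideca-5,12-dien-2-one | CC(=O)CC/C=C(\C)CC[C@H](Br)[C@](C)(O)CC=C
F2 | step 4 | (5E,9S,10R)-9-bromo-10-chloro-6,10-dimethyltrideca-5,12-dien-2-one | CC(=O)CC/C=C(\C)CC[C@H](Br)[C@](C)(Cl)CC=C
F3 | step 3 | (5E,9E)-11-chloro-6,10-dimethylundeca-5,9-dien-2-one | CC(=O)CC/C=C(\C)CC/C=C(\C)CCl
F4 | step 3 | (5E,9E)-6,10-dimethyltrideca-5,9,12-trien-2-one | CC(=O)CC/C=C(\C)CC/C=C(\C)CC=C
F5 | step 3 | 4-[(2R,3R)-3-methyl-3-[(3E)-4-methylhepta-3,6-dien-1-yl]oxiran-2-yl]butan-2-one | CC(=O)CC[C@H]1O[C@]1(C)CC/C=C(\C)CC=C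
F6 | step 6 | (1S,2S,3S,4S)-4-bromo-2-[(3R)-3-hydroxy-3-methylpent-4-en-1-yl]-3-[(2E)-4-hydroxy-4-methylpent-2-en-1-yl]-1,3-dimethylcyclohexan-1-ol | C=C[C@](C)(O)CC[C@H]1[C@](C)(C/C=C/C(C)(C)O)[C@@H](Br)CC[C@]1(C)O
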